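**Plan**

- Numbering: C1 is the ring carbon carrying OH and the C7H2OBz group, C2=C3 is the alkene, C4 carries OBz, C5 and C6 carry OH.
- Retrosynthesis: the O4–benzoyl bond is cut first, then the C4/C5 oxygens are tied into a cyclic carbonate. The C2=C3 alkene and the C6 hydroxyl are folded back into a C3–O–C6 ether bridge with iodine on C2. The C1 hydroxyl and the C2 heteroatom are removed as a syn hydration. Finally C3–C4 and C5–C6 are cut in a retro-[4+2].
- Forward: furan-3-ylmethanol is benzoylated. The furan and vinylene carbonate close the carbocycle as a 7-oxanorbornene with the carbonate ring already fused on. Hydroxymercuration, iodination and zinc open the oxygen bridge. The carbonate is hydrolysed and a lipase installs the O4 benzoate.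
- Enabling feature: C3 and C6 stand 1,4 across the six-membered ring, C6 is oxygenated and C3 is not, and the cis O4/O5 pair on C4/C5 is trans to O6. This is the pattern of the endo vinylene carbonate adduct of a 3-substituted furan whose ring oxygen spans C3 and C6.
- Stereochemistry: cis C4/C5 comes from the ring-locked dienophile, their trans relation to O6 from the endo mode, C1 from bridge-side (exo) hydroxymercuration, and the absolute configuration from the lipase step.

Key step: step 2

Assumption: compounds 5 to 11 are racemic; names and SMILES show the enantiomer that ends in 13. Bicyclic names use 7-oxabicyclo[2.2.1]heptane numbering (bicyclic C1, C2, C3, C4, C5, C6 are target C6, C1, C2, C3, C4, C5). Iodide 8 is drawn as the exo epimer; either epimer at that carbon serves, because it becomes trigonal in step 5.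

Step 1
Reactants: 1 furan-3-ylmethanol; 2 benzoyl chloride
Product: 3 furan-3-ylmethyl benzoate
Conditions: BzCl (1.1 equiv), Et3N, 4-(dimethylamino)pyridine (cat.), CH2Cl2, 0 °C to rt
Reagents that add atoms: none
Why: Acylation of an unhindered primary alcohol by an acid chloride (nucleophilic acyl substitution) is routine, creates no stereocentre and installs the C7 benzoate of the target at the outset.

Step 2
Reactants: 3 furan-3-ylmethyl benzoate; 4 vinylene carbonate
Product: 5 [(1R,4S,5R,6S)-5,6-(carbonyldioxy)-7-oxabicyclo[2.2.1]hept-2-en-2-yl]methyl benzoate (carbonate ring endo; racemic)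
Conditions: 4 (4 equiv, neat), 2,6-di-tert-butyl-4-methylphenol (cat.), sealed tube, 125 °C; chromatographic removal of the exo diastereomer
Reagents that add atoms: none
Why: A concerted, thermally allowed suprafacial [4+2] cycloaddition joins the two furan α-carbons (future C3 and C6) to the two alkene carbons of vinylene carbonate (future C4 and C5), making C3–C4 and C5–C6 together; the closest known reaction is the thermal Diels–Alder addition of furan itself to vinylene carbonate. The six-membered carbocycle is closed by this intermolecular cycloaddition and is formed as the boat of a 7-oxabicyclo[2.2.1]hept-2-ene with the carbonate ring cis-fused to it. C3 and C6 are fixed relative to each other by the oxygen bridge, C4 and C5 are cis because the dienophile is a ring-locked cis alkene, and the relation between the two pairs is set by the endo transition state, which puts the carbonate oxygens anti to the bridge (O4/O5 trans to O6). No regiochemical question arises, since the dienophile is symmetric and the furan 3-substituent can only end on alkene carbon C1. The selectivity the step needs is endo over exo; nothing in the substrate enforces it, so it is secured by separating the diastereomers, and the exo isomer can be cracked back to 3 and 4 on heating. The adduct is racemic and the absolute configuration is settled in step 7.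

Step 3
Reactants: 5 endo adduct
Product: 7 [3-exo-(chloromercurio)-5-endo,6-endo-(carbonyldioxy)-2-exo-hydroxy-7-oxabicyclo[2.2.1]hept-2-endo-yl]methyl benzoate (racemic), via acetoxymercurial 6 (not isolated)
Conditions: Hg(OAc)2 (1.2 equiv), THF–H2O (1:1), rt; then saturated aqueous NaCl
Reagents that add atoms: mercury diacetate, CC(=O)O[Hg]OC(C)=O; water, O; sodium chloride, [Na+].[Cl-]
Why: Hydroxymercuration of a strained bicyclic alkene should proceed, as with norbornene-type alkenes, by syn addition on the exo face with Markovnikov orientation, so that the hydroxyl lands on the fully substituted C1 on the side of the oxygen bridge (the endo face is screened by the carbonate ring), which sets C1 with its OH cis to the future C6 oxygen and puts mercury exo on C2, after which acetate on mercury is exchanged for chloride.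

Step 4
Reactants: 7 chloromercurial
Product: 8 [5-endo,6-endo-(carbonyldioxy)-2-exo-hydroxy-3-exo-iodo-7-oxabicyclo[2.2.1]hept-2-endo-yl]methyl benzoate (racemic)
Conditions: I2 (1.1 equiv), CH2Cl2, rt, dark
Reagents that add atoms: iodine, II
Why: Iododemercuration (electrophilic cleavage of the C–Hg bond by iodine) replaces mercury on C2 by iodine without touching C1, and the configuration at C2 is immaterial because that carbon becomes trigonal in step 5.

Step 5
Reactants: 8 iodide
Product: 10 [(1S,4R,5S,6S)-4,5-(carbonyldioxy)-1,6-dihydroxycyclohex-2-en-1-yl]methyl benzoate (racemic), via alkylzinc iodide 9 (not isolated)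
Conditions: activated Zn dust (5 equiv), THF–H2O (9:1), 40 °C, sonication
Reagents that add atoms: none
Why: Zinc insertion into the C2–I bond followed by β-alkoxy elimination (a Boord-type reductive elimination, the bicyclic counterpart of the Bernet–Vasella fragmentation) should expel the strained C3–O bridge, which lies nearly antiperiplanar to an endo C2–Zn bond, in preference to the C1 hydroxyl, which is never antiperiplanar to it, giving the C2=C3 alkene and leaving the bridge oxygen on C6 as a hydroxyl; no stereocentre is formed and C1, C4, C5 and C6 are untouched.

Step 6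
Reactants: 10 diol carbonate
Product: 11 [(1S,4R,5R,6S)-1,4,5,6-tetrahydroxycyclohex-2-en-1-yl]methyl benzoate (racemic)
Conditions: pyridine–H2O (4:1), 90 °C
Reagents that add atoms: none
Why: Hydrolysis of a five-membered cyclic carbonate in hot aqueous pyridine (acyl substitution at the carbonate carbon, then decarboxylation) is mild enough that a simple benzoate ester is expected to survive, and since only bonds at the carbonate carbon break, no stereocentre is affected.

Step 7
Reactants: 11 tetraol monobenzoate; 12 vinyl benzoate
Product: 13 [(1S,4R,5S,6S)-4-(benzoyloxy)-1,5,6-trihydroxycyclohex-2-en-1-yl]methyl benzoate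
Conditions: immobilised Burkholderia cepacia lipase, 12 (3 equiv), tert-butyl methyl ether–THF, 40 °C, stopped below half conversion; chromatography
Reagents that add atoms: none
Why: Lipase-catalysed irreversible transesterification with a vinyl ester (kinetic resolution) should benzoylate only the least hindered secondary hydroxyl, the allylic O4 (O5 lies between two carbinol carbons, O6 adjoins the quaternary C1 and O1 is tertiary), and, by the empirical size rule for such acylations (small vinylic CH on one side, large C5 on the other), faster in the (4R) enantiomer, so that 13 forms from one antipode while the mirror-image tetraol stays behind and is separated; no stereocentre is created.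

**Compound list**

1 | furan-3-ylmethanol | OCc1ccoc1 | starting material
2 | benzoyl chloride | O=C(Cl)c1ccccc1 | starting material
3 | furan-3-ylmethyl benzoate | O=C(OCc1ccoc1)c1ccccc1 | intermediate
4 | vinylene carbonate (1,3-dioxol-2-one) | O=C1OC=CO1 | starting material
5 | [(1R,4S,5R,6S)-5,6-(carbonyldioxy)-7-oxabicyclo[2.2.1]hept-2-en-2-yl]methyl benzoate, carbonate ring endo (anti to the oxygen bridge), racemic | O=C(OCC1=C[C@@H]2O[C@H]1[C@@H]1OC(=O)O[C@@H]12)c1ccccc1 | intermediate
6 | acetoxymercurial: as 7 with HgOAc in place of HgCl (2-exo-OH, 3-exo-HgOAc, endo carbonate), racemic | O=C(OC[C@@]1(O)[C@H]([Hg]OC(C)=O)[C@@H]2O[C@H]1[C@@H]1OC(=O)O[C@@H]12)c1ccccc1 | intermediate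
7 | [3-exo-(chloromercurio)-5-endo,6-endo-(carbonyldioxy)-2-exo-hydroxy-7-oxabicyclo[2.2.1]hept-2-endo-yl]methyl benzoate, racemic | O=C(OC[C@@]1(O)[C@H]([Hg]Cl)[C@@H]2O[C@H]1[C@@H]1OC(=O)O[C@@H]12)c1ccccc1 | intermediate
8 | [5-endo,6-endo-(carbonyldioxy)-2-exo-hydroxy-3-exo-iodo-7-oxabicyclo[2.2.1]hept-2-endo-yl]methyl benzoate, racemic | O=C(OC[C@@]1(O)[C@H](I)[C@@H]2O[C@H]1[C@@H]1OC(=O)O[C@@H]12)c1ccccc1 | intermediate
9 | alkylzinc iodide: as 8 with ZnI in place of iodine on bicyclic C3, configuration at that carbon not fixed, racemic | O=C(OC[C@@]1(O)C([Zn]I)[C@@H]2O[C@H]1[C@@H]1OC(=O)O[C@@H]12)c1ccccc1 | intermediate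
10 | [(1S,4R,5S,6S)-4,5-(carbonyldioxy)-1,6-dihydroxycyclohex-2-en-1-yl]methyl benzoate (O1 and O6 cis, both trans to the carbonate), racemic | O=C(OC[C@@]1(O)C=C[C@H]2OC(=O)O[C@H]2[C@@H]1O)c1ccccc1 | intermediate
11 | [(1S,4R,5R,6S)-1,4,5,6-tetrahydroxycyclohex-2-en-1-yl]methyl benzoate, racemic | O=C(OC[C@@]1(O)C=C[C@@H](O)[C@@H](O)[C@@H]1O)c1ccccc1 | intermediate
12 | vinyl benzoate | C=COC(=O)c1ccccc1 | starting material
13 | [(1S,4R,5S,6S)-4-(benzoyloxy)-1,5,6-trihydroxycyclohex-2-en-1-yl]methyl benzoate (CNP0217467.1) | O=C(OC[C@@]1(O)C=C[C@@H](OC(=O)c2ccccc2)[C@@H](O)[C@@H]1O)c1ccccc1 | target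

**Step count and risks**

Total step count: 7. Longest linear sequence: 7 steps (1 to 13).

Steps most likely to fail:

Step 5. The alkylzinc may be protonated before it eliminates, or may shed the C1 hydroxyl and so return the bicyclic alkene, instead of opening the bridge. The fallback introduces the C1 oxygen only after the bridge is open. It sets out from 5: Pd(PPh3)4 (cat.) and zinc dust in THF should turn the allylic benzoate into an allylzinc, whose C2 terminus expels the C3–O bridge in the vinylogous form of the same elimination, giving 4,5-(carbonyldioxy)-1-methylidenecyclohex-2-en-6-ol F1. OsO4 with N,N,N',N'-tetramethylethylenediamine in CH2Cl2 at −78 °C, hydrogen-bonded to the allylic C6 hydroxyl, should dihydroxylate the exocyclic alkene on the face of that hydroxyl to give 4,5-(carbonyldioxy)-1-(hydroxymethyl)cyclohex-2-ene-1,6-diol F2. BzCl with 2,4,6-collidine at −40 °C then benzoylates the primary hydroxyl and the route is rejoined at 10.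

Step 7. The enzyme may distinguish the enantiomers poorly, acylate O5 as well, or turn over too slowly with the bulky acyl donor. The fallback uses chemical regiocontrol and a physical resolution. It sets out from 10: 2,2-dimethoxypropane and pyridinium p-toluenesulfonate in acetone give the 1,6-O-isopropylidene derivative of 10 F3. Pyridine–H2O at 90 °C frees the 4,5-diol to give the 1,6-O-isopropylidene derivative of 11 F4. BzCl (1.05 equiv) in pyridine–CH2Cl2 at −40 °C benzoylates the more accessible allylic O4 to give the 1,6-O-isopropylidene derivative of 13 F5, which is resolved by preparative chromatography on a chiral stationary phase (cellulose tris(3,5-dimethylphenylcarbamate)). Aqueous AcOH at 40 °C removes the acetonide and the route is rejoined at 13.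

Step 6. The primary benzoate may be cleaved or may migrate while the carbonate is hydrolysed. The fallback removes both acyl groups and puts the primary ester back. It sets out from 10: K2CO3 in MeOH at rt gives 1-(hydroxymethyl)cyclohex-2-ene-1,4,5,6-tetrol F6 with the relative configuration of 11. BzCl (1 equiv) in pyridine at −40 °C acylates the primary hydroxyl selectively and the route is rejoined at 11.

**Further compounds**

F1 | step 5 | 4,5-(carbonyldioxy)-1-methylidenecyclohex-2-en-6-ol, O6 trans to the carbonate, racemic | C=C1C=C[C@H]2OC(=O)O[C@H]2[C@@H]1O
F2 | step 5 | 4,5-(carbonyldioxy)-1-(hydroxymethyl)cyclohex-2-ene-1,6-diol, relative configuration of 10, racemic | OC[C@@]1(O)C=C[C@H]2OC(=O)O[C@H]2[C@@H]1O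
F3 | step 7 | 1,6-O-isopropylidene derivative of 10, racemic | O=C(OC[C@@]1(OC(C)(C)O2)C=C[C@H]3OC(=O)O[C@H]3[C@@H]12)c1ccccc1
F4 | step 7 | 1,6-O-isopropylidene derivative of 11, racemic | O=C(OC[C@@]1(OC(C)(C)O2)C=C[C@@H](O)[C@@H](O)[C@@H]12)c1ccccc1
F5 | step 7 | 1,6-O-isopropylidene derivative of 13, made racemic and resolved | O=C(OC[C@@]1(OC(C)(C)O2)C=C[C@@H](OC(=O)c3ccccc3)[C@@H](O)[C@@H]12)c1ccccc1
F6 | step 6 | 1-(hydroxymethyl)cyclohex-2-ene-1,4,5,6-tetrol, relative configuration of 11, racemic | OC[C@@]1(O)C=C[C@@H](O)[C@@H](O)[C@@H]1O
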